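## Retrosynthetic overview
1. Ring letters: A is the biaryl ring with para-OH, B the ring with OH next to the ether O, C the para-phenylene ring, D the biaryl ring with ortho-OH. The target comes from its trimethyl ether. The trimethyl ether comes from the key step, a sulfur-atom extrusion that contracts a 17-membered thia-macrocycle (A–CH2–S–CH2–B) to the 16-membered ring and creates the A–B ethano bridge.
2. The thia-macrocycle comes from an intramolecular B-alkyl Suzuki closure of the C–D ethano bridge (styrene on ring D, chloride on ring C).
3. The open chain comes from a cross-selective thioether union of an A–D biaryl benzyl bromide with a B–O–C diaryl ether benzyl bromide.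
4. The A–D bond comes from ortho-lithiation, zincation and Negishi coupling, and the B–O–C bond from an Ullmann coupling. All carbon comes from two cresols, two halophenols and a vinylboron C2 unit.
5. Ring order: the four benzene rings are bought. The only ring made is the macrocycle, first 17-membered (step 10) and then 16-membered (step 11).

Assumption: the SMILES has no stereodescriptor and the molecule has no stereocentre, so the hindered A–D axis is left unspecified, the compound is made exactly as drawn, and no step has to set configuration.

## Route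

Step 1
Reactants: 1 m-cresol (3-methylphenol)
Product: 3 4-iodo-3-methylanisole (1-iodo-4-methoxy-2-methylbenzene), via 4-iodo-3-methylphenol 2 (not isolated)
Conditions: NIS, p-TsOH (10 mol %), MeCN, 0 °C to rt; then K2CO3, MeI, 40 °C, same flask
Reagents that add atoms: N-iodosuccinimide, O=C1CCC(=O)N1I; iodomethane, CI
Why: Electrophilic aromatic iodination with acid-activated NIS goes para to the strongly directing OH (the carbon next to CH3 that becomes the biaryl carbon of ring A), and Williamson O-methylation in the same flask installs the methyl ether that is kept until the last step.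

Step 2
Reactants: 4 3-bromophenol
Product: 5 3-bromoanisole
Conditions: MeI, K2CO3, acetone, reflux
Reagents that add atoms: iodomethane, CI
Why: This is a Williamson ether synthesis, and the OMe group serves both as the protecting group of ring D and as the directing group for step 3.

Step 3
Reactants: 5 3-bromoanisole; 3 4-iodo-3-methylanisole
Product: 8 2'-bromo-4,6'-dimethoxy-2-methyl-1,1'-biphenyl, via 2-bromo-6-methoxyphenyllithium 6 (not isolated), via 2-bromo-6-methoxyphenylzinc chloride 7 (not isolated)
Conditions: LDA, THF, −78 °C; ZnCl2, −78 °C to rt; 3, Pd(PPh3)4 (5 mol %), 60 °C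
Reagents that add atoms: none
Why: Directed ortho-metalation followed by Negishi coupling works because the C–H between OMe and Br is the most acidic and is lithiated at −78 °C without benzyne formation, ZnCl2 gives a thermally stable arylzinc, and zerovalent palladium inserts into the C–I bond of 3 much faster than into the hindered C–Br bond, so the 1,2,3-pattern of ring D and the A–D bond are set in one flask.

Step 4
Reactants: 8 2'-bromo-4,6'-dimethoxy-2-methyl-1,1'-biphenyl
Product: 9 2'-bromo-2-(bromomethyl)-4,6'-dimethoxy-1,1'-biphenyl
Conditions: NBS, AIBN (cat.), PhCF3, reflux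
Reagents that add atoms: N-bromosuccinimide, O=C1CCC(=O)N1Br
Why: In this Wohl–Ziegler radical bromination the single benzylic CH3 is the only abstractable C–H, and the non-polar solvent with an initiator suppresses ionic bromination of the anisole rings.

Step 5
Reactants: 10 p-cresol (4-methylphenol)
Product: 12 2-bromo-4-methylanisole, via 2-bromo-4-methylphenol 11 (not isolated)
Conditions: NBS, MeCN, 0 °C; then K2CO3, MeI, 40 °C, same flask
Reagents that add atoms: N-bromosuccinimide, O=C1CCC(=O)N1Br; iodomethane, CI
Why: Electrophilic bromination of a para-blocked phenol can only go ortho to OH (the future ether carbon of ring B), and Williamson O-methylation in the same flask protects the phenol.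

Step 6
Reactants: 12 2-bromo-4-methylanisole; 13 4-chlorophenol
Product: 14 2-(4-chlorophenoxy)-1-methoxy-4-methylbenzene
Conditions: CuI (10 mol %), N,N-dimethylglycine (30 mol %), Cs2CO3, dioxane, 100 °C
Reagents that add atoms: none
Why: In this ligand-accelerated Ullmann diaryl ether synthesis copper activates the aryl bromide but not the aryl chloride of 13, which is kept as the handle for step 10.

Step 7
Reactants: 14 2-(4-chlorophenoxy)-1-methoxy-4-methylbenzene
Product: 15 4-(bromomethyl)-2-(4-chlorophenoxy)-1-methoxybenzene
Conditions: NBS, AIBN (cat.), PhCF3, reflux; used crude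
Reagents that add atoms: N-bromosuccinimide, O=C1CCC(=O)N1Br
Why: This Wohl–Ziegler bromination is run before any ArCH2CH2Ar bridge exists, so the para-methoxy-activated CH3 is the only benzylic C–H in the molecule.

Step 8
Reactants: 15 4-(bromomethyl)-2-(4-chlorophenoxy)-1-methoxybenzene; 9 2'-bromo-2-(bromomethyl)-4,6'-dimethoxy-1,1'-biphenyl
Product: 18 (2'-bromo-4,6'-dimethoxybiphenyl-2-yl)methyl 3-(4-chlorophenoxy)-4-methoxybenzyl sulfide, via benzylisothiouronium bromide 16 (not isolated), via sodium benzylthiolate 17 (not isolated)
Conditions: 15, thiourea, EtOH, reflux; NaOH (aq), N2, reflux; then 9, THF, 0 °C to rt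
Reagents that add atoms: thiourea, NC(N)=S
Why: The thiourea route (SN2 alkylation of thiourea, alkaline hydrolysis to the thiolate, SN2 on the second benzylic bromide) joins the two different benzyl units with complete cross-selectivity, which a direct reductive coupling of two benzyl bromides cannot give.

Step 9
Reactants: 18 open-chain bromo chloro sulfide; 19 potassium vinyltrifluoroborate
Product: 20 (2'-ethenyl-4,6'-dimethoxybiphenyl-2-yl)methyl 3-(4-chlorophenoxy)-4-methoxybenzyl sulfide
Conditions: PdCl2(dppf) (5 mol %), Cs2CO3, THF/H2O 9:1, 80 °C
Reagents that add atoms: none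
Why: In this Suzuki–Miyaura vinylation dppf-ligated zerovalent palladium inserts into the C–Br bond of ring D but not into the electron-rich C–Cl bond of ring C, and the thioether is tolerated.

Step 10
Reactants: 20 ring D styrene with ring C chloride
Product: 22 17-membered thia-macrocycle (trimethyl ether of the target with CH2–S–CH2 in place of the ring A–ring B bridge), via B-alkyl-9-BBN adduct 21 (not isolated)
Conditions: 9-BBN, THF, rt; then slow addition to Pd(OAc)2 (10 mol %), SPhos (20 mol %), K3PO4, dioxane/H2O, 90 °C, 2 mM
Reagents that add atoms: none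
Why: Anti-Markovnikov hydroboration is followed by an intramolecular B-alkyl Suzuki–Miyaura coupling in which SPhos-ligated zerovalent palladium opens the aryl chloride, and slow addition together with the long flexible CH2–S–CH2 hinge lets closure of the 17-membered ring beat oligomerisation.

Step 11
Reactants: 22 17-membered thia-macrocycle
Product: 24 trimethyl ether of the target (16-membered ring), via dibenzylnickel bipyridine metallacycle 23 (not isolated)
Conditions: Ni(cod)2 (2.5 equiv), 2,2'-bipyridine (2.5 equiv), THF, 5 mM, 60 °C, Ar; then air, filtration through silica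
Reagents that add atoms: none
Why: Proposed new method: thermal sulfur-atom deletion from a macrocyclic dibenzyl sulfide by stoichiometric zerovalent nickel, in which electron-rich bipyridine-ligated nickel inserts stepwise into the two weak benzylic C–S bonds, sulfur is taken out as insoluble NiS, and the ring-bound dibenzylnickel 23 has no β-hydrogen and can only undergo C(sp3)–C(sp3) reductive elimination, so the A–B ethano bridge forms and the ring contracts from 17 to 16 members; a benzyl radical that leaks out stays tethered to its partner and recombines to the same product, and aryl ethers are inert to this reagent at 60 °C; the closest known reaction types are the nickel–bipyridine desulfurative ring contraction of cyclic diaryl sulfides (thianthrene to dibenzothiophene) and the photochemical phosphite-mediated sulfur extrusion from thiacyclophanes, neither of which has been shown as a thermal metal-mediated process on a benzylic C–S–C unit in a macrocycle.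

Step 12
Reactants: 24 trimethyl ether of the target
Product: 26 target, via tris(dibromoboryl) ether 25 (not isolated)
Conditions: BBr3, CH2Cl2, −78 °C to rt; then H2O
Reagents that add atoms: none
Why: In this Lewis-acid ether cleavage BBr3 cleaves the three aryl methyl ethers by bromide attack on the O-methyl carbons, the diaryl ether has no sp3 C–O bond and is untouched, and water hydrolyses the boron aryloxides.

## Compound list
1 | m-cresol | Cc1cccc(O)c1 | starting material
2 | 4-iodo-3-methylphenol | Cc1cc(O)ccc1I | intermediate
3 | 4-iodo-3-methylanisole | COc1ccc(I)c(C)c1 | intermediate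
4 | 3-bromophenol | Oc1cccc(Br)c1 | starting material
5 | 3-bromoanisole | COc1cccc(Br)c1 | intermediate
6 | 2-bromo-6-methoxyphenyllithium | [Li]c1c(Br)cccc1OC | intermediate
7 | 2-bromo-6-methoxyphenylzinc chloride | Cl[Zn]c1c(Br)cccc1OC | intermediate
8 | 2'-bromo-4,6'-dimethoxy-2-methyl-1,1'-biphenyl | COc1ccc(c(C)c1)-c1c(Br)cccc1OC | intermediate
9 | 2'-bromo-2-(bromomethyl)-4,6'-dimethoxy-1,1'-biphenyl | COc1ccc(c(CBr)c1)-c1c(Br)cccc1OC | intermediate
10 | p-cresol | Cc1ccc(O)cc1 | starting material
11 | 2-bromo-4-methylphenol | Cc1ccc(O)c(Br)c1 | intermediate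
12 | 2-bromo-4-methylanisole | COc1ccc(C)cc1Br | intermediate
13 | 4-chlorophenol | Oc1ccc(Cl)cc1 | starting material
14 | 2-(4-chlorophenoxy)-1-methoxy-4-methylbenzene | COc1ccc(C)cc1Oc1ccc(Cl)cc1 | intermediate
15 | 4-(bromomethyl)-2-(4-chlorophenoxy)-1-methoxybenzene | COc1ccc(CBr)cc1Oc1ccc(Cl)cc1 | intermediate
16 | S-[3-(4-chlorophenoxy)-4-methoxybenzyl]isothiouronium bromide | COc1ccc(CSC(N)=[NH2+])cc1Oc1ccc(Cl)cc1.[Br-] | intermediate
17 | sodium [3-(4-chlorophenoxy)-4-methoxyphenyl]methanethiolate | COc1ccc(C[S-])cc1Oc1ccc(Cl)cc1.[Na+] | intermediate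
18 | (2'-bromo-4,6'-dimethoxybiphenyl-2-yl)methyl 3-(4-chlorophenoxy)-4-methoxybenzyl sulfide | COc1ccc(c(CSCc2ccc(OC)c(Oc3ccc(Cl)cc3)c2)c1)-c1c(Br)cccc1OC | intermediate
19 | potassium vinyltrifluoroborate | C=C[B-](F)(F)F.[K+] | starting material
20 | (2'-ethenyl-4,6'-dimethoxybiphenyl-2-yl)methyl 3-(4-chlorophenoxy)-4-methoxybenzyl sulfide | COc1ccc(c(CSCc2ccc(OC)c(Oc3ccc(Cl)cc3)c2)c1)-c1c(C=C)cccc1OC | intermediate
21 | B-alkyl-9-BBN adduct of 20 (boron on the terminal carbon) | COc1ccc(c(CSCc2ccc(OC)c(Oc3ccc(Cl)cc3)c2)c1)-c1c(CCB2C3CCCC2CCC3)cccc1OC | intermediate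
22 | 17-membered thia-macrocycle (A–CH2–S–CH2–B) | COc1ccc2c(c1)CSCc1ccc(OC)c(c1)Oc1ccc(cc1)CCc1cccc(OC)c1-2 | intermediate
23 | 17-membered dibenzylnickel metallacycle carrying 2,2'-bipyridine (Ni in place of S of 22) | COc1ccc2c(c1)C[Ni]Cc1ccc(OC)c(c1)Oc1ccc(cc1)CCc1cccc(OC)c1-2.c1ccc(nc1)-c1ccccn1 | intermediate
24 | trimethyl ether of the target | COc1ccc2c(c1)CCc1ccc(OC)c(c1)Oc1ccc(cc1)CCc1cccc(OC)c1-2 | intermediate
25 | tris(dibromoboryl) ether of the target | BrB(Br)Oc1ccc2c(c1)CCc1ccc(OB(Br)Br)c(c1)Oc1ccc(cc1)CCc1cccc(OB(Br)Br)c1-2 | intermediate
26 | target | Oc1ccc2c(c1)CCc1ccc(O)c(c1)Oc1ccc(cc1)CCc1cccc(O)c1-2 | target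

## Step count and risks
Total steps: 12. Longest linear sequence: 8 (steps 2, 3, 4, 8, 9, 10, 11, 12; the branches from 1 and from 10 are equally long).

**Step 11 (the new reaction).**
- Risk: the nickel may stop after one C–S insertion, or give the ring-opened hydrodesulfurised product on work-up.
- Fallback (known chemistry): it sets out from 22 and comes back at 24. Compound 22 is oxidised with H2O2/Na2WO4 to the macrocyclic sulfone F1. F1 is then subjected to flash vacuum pyrolysis (600 °C, 0.01 mbar) or 254 nm photolysis, the established sulfone-extrusion route to cyclophanes. SO2 leaves, and the tethered benzyl radical pair cannot disproportionate, so it recombines to 24.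

**Step 10 (macrocyclisation).**
- Risk: oligomerisation, slow insertion into the electron-rich aryl chloride, or protodeboronation.
- Fallback: it sets out from 20 and comes back at 22, and closes the ring by olefin metathesis instead of cross-coupling. The aryl chloride of 20 is vinylated with 19 (Pd(OAc)2, SPhos, K3PO4, dioxane/H2O, 100 °C) to the divinyl sulfide F2. Ring-closing metathesis with the second-generation Grubbs catalyst (toluene, 80 °C, 1 mM) gives the macrocyclic stilbene F3. F3 is drawn as Z, and its geometry does not matter for the next step. Diimide (TsNHNH2, NaOAc, THF/H2O, reflux), which sulfur does not poison, saturates the alkene to 22.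

**Step 3 (hindered, chemoselective Negishi coupling).**
- Risk: the coupling may be slow because three ortho substituents meet, and the C–Br bond may be attacked.
- Fallback: it sets out from 5 and 3 and comes back at 8, with the polarity of the two rings inverted. Compound 5 is lithiated as before (6) and quenched with I2 to give 1-bromo-2-iodo-3-methoxybenzene F4. Compound 3 is borylated (B2pin2, PdCl2(dppf), KOAc, dioxane, 80 °C) to the pinacol boronate F5. Suzuki–Miyaura coupling of F4 and F5 (Pd(PPh3)4, Na2CO3, DME/H2O, 85 °C) takes place at the C–I bond and gives 8.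

Further compounds
F1 | step 11 | 17-membered macrocyclic sulfone (S,S-dioxide of 22) | COc1ccc2c(c1)CS(=O)(=O)Cc1ccc(OC)c(c1)Oc1ccc(cc1)CCc1cccc(OC)c1-2
F2 | step 10 | (2'-ethenyl-4,6'-dimethoxybiphenyl-2-yl)methyl 3-(4-ethenylphenoxy)-4-methoxybenzyl sulfide | COc1ccc(c(CSCc2ccc(OC)c(Oc3ccc(C=C)cc3)c2)c1)-c1c(C=C)cccc1OC
F3 | step 10 | 17-membered thia-macrocycle with a (Z)-CH=CH bridge between ring C and ring D | COc1ccc2c(c1)CSCc1ccc(OC)c(c1)Oc1ccc(cc1)/C=C\c1cccc(OC)c1-2
F4 | step 3 | 1-bromo-2-iodo-3-methoxybenzene | COc1cccc(Br)c1I
F5 | step 3 | 2-(4-methoxy-2-methylphenyl)-4,4,5,5-tetramethyl-1,3,2-dioxaborolane | COc1ccc(B2OC(C)(C)C(C)(C)O2)c(C)c1
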